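The carbocyclic ring of the 1-aryl-1,2-dihydronaphthalene is cut at C1–C2 and C3=C4: C2–C3, each carrying one oxygenated carbon (acetoxymethyl, formyl), are succinaldehyde, while C1, which bears the 4-hydroxyaryl ring, and the benzylic sp2 carbon C4 are the two electrophilic carbons of one arene partner. In one amine-catalysed operation a succinaldehyde enamine adds 1,6 to a para-quinone methide and the second aldehyde arm condenses with the ortho aryl aldehyde, closing the ring and setting C1 and C2; borohydride in the same flask then fixes C2. The precursor is a racemic 3-aryl-1-hydroxyphthalan lactol with both phenols free, a masked ortho-formyl para-quinone methide.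

Key step: step 7

Remark: the target SMILES is read as the trans (1S,2R) isomer. Compounds 6 to 8 are made racemic at the carbinol carbon on purpose, because that centre is destroyed in step 7.

Step 1
Reactants: 1 6-bromovanillin (2-bromo-4-hydroxy-5-methoxybenzaldehyde)
Product: 2 2-bromo-4-(tert-butyldimethylsilyloxy)-5-methoxybenzaldehyde
Conditions: TBSCl, imidazole, DMF, 0 °C → rt
Reagents that add atoms: tert-butyldimethylsilyl chloride, CC(C)(C)[Si](C)(C)Cl
Why: Imidazole-promoted O-silylation of the phenol is routine for vanillin-type substrates and is done before acetal formation so that no free-phenol acetal, which would be very acid-labile, has to be handled.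

Step 2
Reactants: 2 2-bromo-4-(tert-butyldimethylsilyloxy)-5-methoxybenzaldehyde
Product: 3 [5-bromo-4-(dimethoxymethyl)-2-methoxyphenoxy](tert-butyl)dimethylsilane
Conditions: HC(OMe)3, MeOH, PPTS (cat.), 40 °C; Et3N quench; Et3N-deactivated silica
Reagents that add atoms: trimethyl orthoformate, COC(OC)OC; methanol, CO
Why: Acid-catalysed acetalisation with the orthoester as water scavenger masks the formyl group against the organolithium of step 4, and catalytic PPTS in methanol is too weak to cleave an aryl silyl ether.

Step 3
Reactants: 4 vanillin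
Product: 5 4-(tert-butyldimethylsilyloxy)-3-methoxybenzaldehyde
Conditions: TBSCl, imidazole, DMF, rt
Reagents that add atoms: tert-butyldimethylsilyl chloride, CC(C)(C)[Si](C)(C)Cl
Why: The same imidazole-promoted phenol silylation removes the acidic proton that would quench the aryllithium and keeps the aldehyde electrophilic.

Step 4
Reactants: 3 [5-bromo-4-(dimethoxymethyl)-2-methoxyphenoxy](tert-butyl)dimethylsilane; 5 4-(tert-butyldimethylsilyloxy)-3-methoxybenzaldehyde
Product: 6 rac-[5-(tert-butyldimethylsilyloxy)-2-(dimethoxymethyl)-4-methoxyphenyl][4-(tert-butyldimethylsilyloxy)-3-methoxyphenyl]methanol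
Conditions: n-BuLi (1.05 equiv), THF, −78 °C; then 5, −78 → −40 °C; H2O quench
Reagents that add atoms: none
Why: Bromine–lithium exchange outruns any attack of n-BuLi on the acetal or silyl ethers at −78 °C, and the acetal-chelated aryllithium adds 1,2 to the non-enolisable aldehyde; the carbinol centre may be racemic because step 7 erases it.

Step 5
Reactants: 6 rac-[5-(tert-butyldimethylsilyloxy)-2-(dimethoxymethyl)-4-methoxyphenyl][4-(tert-butyldimethylsilyloxy)-3-methoxyphenyl]methanol
Product: 8 3-(4-hydroxy-3-methoxyphenyl)-6-methoxy-1,3-dihydroisobenzofuran-1,5-diol (racemic anomeric mixture), via bis-silyl lactol 7 (not isolated)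
Conditions: 0.5 M aq. HCl (0.2 equiv), THF/H2O (6:1), 0 °C → rt; then AcOH (3 equiv), Bu4NF (2.5 equiv), same flask, 0 °C → rt; pH 7 phosphate work-up
Reagents that add atoms: water, O
Why: Dilute acid hydrolyses the electron-rich aryl dimethyl acetal and the neighbouring carbinol traps the aldehyde as the five-membered lactol (acetal hydrolysis with hemiacetal closure), after which acetic-acid-buffered fluoride cleaves both aryl silyl ethers (fluoride desilylation) at a pH too mild to ionise the benzhydrylic C–O bond.

Step 6
Reactants: 9 2,5-dimethoxytetrahydrofuran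
Product: 10 succinaldehyde (butanedial)
Conditions: H2O, 90 °C; MeOH distilled off; CH2Cl2 extraction; solution used at once
Reagents that add atoms: water, O
Why: Neutral hydrolysis of the cyclic bis-acetal in hot water frees the dialdehyde, which oligomerises on storage and is therefore made fresh and used in excess.

Step 7
Reactants: 8 3-(4-hydroxy-3-methoxyphenyl)-6-methoxy-1,3-dihydroisobenzofuran-1,5-diol; 10 succinaldehyde
Product: 14 (1S,2R)-7-hydroxy-2-(hydroxymethyl)-1-(4-hydroxy-3-methoxyphenyl)-6-methoxy-1,2-dihydronaphthalene-3-carbaldehyde, via quinone methide 11 (not isolated), via trialdehyde 12 (not isolated), via dialdehyde 13 (not isolated)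
Conditions: (R)-2-[diphenyl(trimethylsilyloxy)methyl]pyrrolidine (20 mol%), 4-nitrobenzoic acid (20 mol%), 10 (2.5 equiv, slow addition), CH2Cl2/MeCN (4:1), 0 °C → rt; then EtOH, NaBH4, −78 °C; aq. NH4Cl at −78 °C
Reagents that add atoms: none
Why: Proposed new method: the acid co-catalyst lets the para-hydroxyl of lactol 8 expel the benzhydrylic ring oxygen, giving the doubly aryl-stabilised ortho-formyl para-quinone methide 11 reversibly and in low concentration, and the enamine formed from succinaldehyde and the diarylprolinol silyl ether adds to its exocyclic carbon in a 1,6-sense (C1–C2 bond) with rearomatisation to 12. The closest known reaction types are amine-catalysed enantioselective 1,6-additions of aldehyde enamines to para-quinone methides, SN1-type α-alkylations of aldehydes with benzhydrols, and Michael/carbonyl-addition cascades of succinaldehyde under diarylprolinol silyl ether catalysis. The unbranched CH2CHO arm of 12 then forms a second enamine and closes the only new ring, the carbocycle C8a–C1–C2–C3=C4–C4a, by a 6-(enolexo)-exo-trig aldol onto the ortho aryl aldehyde, whose dehydration to the styrene-conjugated enal 13 is irreversible, whereas the α-branched aldehyde forms an enamine slowly and could only reach a five-membered aldol that cannot dehydrate. C2 is set by the catalyst, whose diphenyl(silyloxy)methyl group screens one enamine face (the (R)-catalyst is predicted by analogy with enamine Michael additions and is to be confirmed at 14), and C1 by an open synclinal approach that keeps the formyl-bearing aryl group away from the enamine chain, the topicity that gives syn adducts with nitroalkenes and here the trans ring; the racemic carbinol centre of 8 vanishes in 11, so both enantiomers of 8 converge. The step needs attack at the quinone methide carbon in preference to the aryl aldehyde and cross-reaction in preference to succinaldehyde self-aldol, which the far higher electrophilicity of 11, the para-hydroxyl that deactivates the aryl aldehyde, and slow addition of excess 10 should secure. NaBH4 at −78 °C (aldehyde-over-enal borohydride selectivity) then reduces only the saturated α-branched formyl group of 13, since the enal is a vinylogous ester of the para-phenolate, and this freezes C2 before it can epimerise; any cis isomer is removed by chromatography of 14.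

Step 8
Reactants: 14 (1S,2R)-7-hydroxy-2-(hydroxymethyl)-1-(4-hydroxy-3-methoxyphenyl)-6-methoxy-1,2-dihydronaphthalene-3-carbaldehyde
Product: 15 [(1S,2R)-3-formyl-7-hydroxy-1-(4-hydroxy-3-methoxyphenyl)-6-methoxy-1,2-dihydronaphthalen-2-yl]methyl acetate (CNP0549177.1)
Conditions: immobilised Candida antarctica lipase B (CAL-B), vinyl acetate (5 equiv), THF, 35 °C; filtration
Reagents that add atoms: vinyl acetate, CC(=O)OC=C
Why: Lipase-catalysed irreversible transesterification with an enol ester acylates primary aliphatic alcohols and leaves phenols untouched, and its neutral conditions spare the enal and the two stereocentres, neither of which is set or changed here.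

Compound list
1 | 6-bromovanillin (2-bromo-4-hydroxy-5-methoxybenzaldehyde) | O=Cc1cc(OC)c(O)cc1Br | starting material
2 | 2-bromo-4-(tert-butyldimethylsilyloxy)-5-methoxybenzaldehyde | O=Cc1cc(OC)c(O[Si](C)(C)C(C)(C)C)cc1Br | intermediate
3 | [5-bromo-4-(dimethoxymethyl)-2-methoxyphenoxy](tert-butyl)dimethylsilane | COC(OC)c1cc(OC)c(O[Si](C)(C)C(C)(C)C)cc1Br | intermediate
4 | vanillin (4-hydroxy-3-methoxybenzaldehyde) | O=Cc1ccc(O)c(OC)c1 | starting material
5 | 4-(tert-butyldimethylsilyloxy)-3-methoxybenzaldehyde | O=Cc1ccc(O[Si](C)(C)C(C)(C)C)c(OC)c1 | intermediate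
6 | rac-[5-(tert-butyldimethylsilyloxy)-2-(dimethoxymethyl)-4-methoxyphenyl][4-(tert-butyldimethylsilyloxy)-3-methoxyphenyl]methanol | COC(OC)c1cc(OC)c(O[Si](C)(C)C(C)(C)C)cc1C(O)c1ccc(O[Si](C)(C)C(C)(C)C)c(OC)c1 | intermediate
7 | 5-(tert-butyldimethylsilyloxy)-3-[4-(tert-butyldimethylsilyloxy)-3-methoxyphenyl]-6-methoxy-1,3-dihydroisobenzofuran-1-ol (racemic, anomeric mixture) | OC1OC(c2ccc(O[Si](C)(C)C(C)(C)C)c(OC)c2)c2cc(O[Si](C)(C)C(C)(C)C)c(OC)cc21 | intermediate (not isolated)
8 | 3-(4-hydroxy-3-methoxyphenyl)-6-methoxy-1,3-dihydroisobenzofuran-1,5-diol (racemic, anomeric mixture, in equilibrium with the open hydroxy aldehyde) | OC1OC(c2ccc(O)c(OC)c2)c2cc(O)c(OC)cc21 | intermediate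
9 | 2,5-dimethoxytetrahydrofuran (cis/trans mixture) | COC1CCC(OC)O1 | starting material
10 | succinaldehyde (butanedial) | O=CCCC=O | intermediate
11 | 4-hydroxy-5-methoxy-2-[(3-methoxy-4-oxocyclohexa-2,5-dien-1-ylidene)methyl]benzaldehyde (exocyclic alkene geometry not defined) | COC1=CC(=Cc2cc(O)c(OC)cc2C=O)C=CC1=O | intermediate (not isolated)
12 | (2S)-2-[(S)-(2-formyl-5-hydroxy-4-methoxyphenyl)(4-hydroxy-3-methoxyphenyl)methyl]butanedial | COc1cc(ccc1O)[C@H]([C@@H](C=O)CC=O)c1cc(O)c(OC)cc1C=O | intermediate (not isolated)
13 | (1S,2R)-7-hydroxy-1-(4-hydroxy-3-methoxyphenyl)-6-methoxy-1,2-dihydronaphthalene-2,3-dicarbaldehyde (trans) | COc1cc([C@H]2c3cc(O)c(OC)cc3C=C(C=O)[C@@H]2C=O)ccc1O | intermediate (not isolated)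
14 | (1S,2R)-7-hydroxy-2-(hydroxymethyl)-1-(4-hydroxy-3-methoxyphenyl)-6-methoxy-1,2-dihydronaphthalene-3-carbaldehyde (trans) | COc1cc([C@H]2c3cc(O)c(OC)cc3C=C(C=O)[C@@H]2CO)ccc1O | intermediate
15 | [(1S,2R)-3-formyl-7-hydroxy-1-(4-hydroxy-3-methoxyphenyl)-6-methoxy-1,2-dihydronaphthalen-2-yl]methyl acetate | COc1cc([C@H]2c3cc(O)c(OC)cc3C=C(C=O)[C@@H]2COC(C)=O)ccc1O | target

Total step count: 8
Longest linear sequence: 6 steps (steps 1, 2, 4, 5, 7, 8)

Steps most likely to fail

1. Step 7. The lactol may not ionise to the quinone methide under conditions the enamine survives, succinaldehyde may self-condense faster than it is intercepted, or the 1,6-addition may show poor facial or trans selectivity. The fallback uses auxiliary-controlled known chemistry, sets out from 5 and 3 and returns at 15. Horner–Wadsworth–Emmons olefination of 5 with diethyl {2-oxo-2-[(4S)-2-oxo-4-phenyloxazolidin-3-yl]ethyl}phosphonate (LiCl, iPr2NEt, MeCN) would give the (E)-N-enoyl oxazolidinone F1. The aryllithium from 3 (n-BuLi, −78 °C), transmetallated with MgBr2·OEt2 and CuBr·SMe2, should add to the chelated syn-s-cis enoyl imide on the face away from the 4-phenyl group and give the 3,3-diarylpropanoyl imide F2, in which the future C1 is set. Enolisation with NaN(SiMe3)2 and allylation with allyl iodide at −78 °C, again anti to the phenyl group of the chelated (Z)-enolate, would give the α-allyl imide F3 and set the future C2. LiBH4 in wet THF removes the auxiliary to give the primary alcohol F4, which is acetylated (Ac2O, pyridine, DMAP) while both phenols are still silylated, giving the acetate F5. Lemieux–Johnson cleavage of the alkene (OsO4 cat., NaIO4, 2,6-lutidine, dioxane/H2O) gives the aldehyde F6. Dilute aqueous acid then frees the aryl aldehyde and dibenzylammonium trifluoroacetate closes the ring by intramolecular aldol condensation to the bis-silylated target F7, and buffered Bu4NF/AcOH gives 15. The (4S)-auxiliary is the one the chelation models call for at both centres.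

2. Step 8. The enzyme may reject the β-branched primary alcohol, or a phenol may be acylated in competition. The fallback sets out from 14 and returns at 15: exhaustive acetylation (Ac2O, pyridine, 0 °C) would give the triacetate F8, and the two aryl acetates, far more labile than the alkyl acetate, are then removed selectively with NH4OAc in aqueous MeOH at rt.

3. Step 5. Acid unmasking may ionise the benzhydrylic C–O bond (oligomerisation or dehydration to an isobenzofuran), or desilylation may stall in the wet one-flask medium. The fallback avoids the acetal and every acidic operation, sets out from 2 and returns at 7. Aldehyde 2 is protected in the flask as the lithium α-amino alkoxide F9 with LiN(Me)CH2CH2NMe2 (THF, −20 °C). Bromine–lithium exchange with n-BuLi (−78 °C) and addition of 5 follow. Neutral aqueous work-up collapses the amino alkoxide, and the freed hydroxy aldehyde closes to the bis-silyl lactol 7. This is then desilylated with Bu4NF/AcOH in THF alone to give 8.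

Further compounds
F1 | step 7 | (4S)-3-[(E)-3-[4-(tert-butyldimethylsilyloxy)-3-methoxyphenyl]prop-2-enoyl]-4-phenyloxazolidin-2-one | COc1cc(/C=C/C(=O)N2[C@@H](c3ccccc3)COC2=O)ccc1O[Si](C)(C)C(C)(C)C
F2 | step 7 | (4S)-3-[(3S)-3-[5-(tert-butyldimethylsilyloxy)-2-(dimethoxymethyl)-4-methoxyphenyl]-3-[4-(tert-butyldimethylsilyloxy)-3-methoxyphenyl]propanoyl]-4-phenyloxazolidin-2-one | COc1cc(ccc1O[Si](C)(C)C(C)(C)C)[C@H](CC(=O)N1[C@@H](c2ccccc2)COC1=O)c1cc(O[Si](C)(C)C(C)(C)C)c(OC)cc1C(OC)OC
F3 | step 7 | (4S)-3-[(2S)-2-[(S)-[5-(tert-butyldimethylsilyloxy)-2-(dimethoxymethyl)-4-methoxyphenyl][4-(tert-butyldimethylsilyloxy)-3-methoxyphenyl]methyl]pent-4-enoyl]-4-phenyloxazolidin-2-one | COc1cc(ccc1O[Si](C)(C)C(C)(C)C)[C@H]([C@@H](C(=O)N1[C@@H](c2ccccc2)COC1=O)CC=C)c1cc(O[Si](C)(C)C(C)(C)C)c(OC)cc1C(OC)OC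
F4 | step 7 | (2S)-2-[(S)-[5-(tert-butyldimethylsilyloxy)-2-(dimethoxymethyl)-4-methoxyphenyl][4-(tert-butyldimethylsilyloxy)-3-methoxyphenyl]methyl]pent-4-en-1-ol | COc1cc(ccc1O[Si](C)(C)C(C)(C)C)[C@H]([C@@H](CO)CC=C)c1cc(O[Si](C)(C)C(C)(C)C)c(OC)cc1C(OC)OC
F5 | step 7 | (2S)-2-[(S)-[5-(tert-butyldimethylsilyloxy)-2-(dimethoxymethyl)-4-methoxyphenyl][4-(tert-butyldimethylsilyloxy)-3-methoxyphenyl]methyl]pent-4-enyl acetate | COc1cc(ccc1O[Si](C)(C)C(C)(C)C)[C@H]([C@@H](COC(C)=O)CC=C)c1cc(O[Si](C)(C)C(C)(C)C)c(OC)cc1C(OC)OC
F6 | step 7 | (2S)-2-[(S)-[5-(tert-butyldimethylsilyloxy)-2-(dimethoxymethyl)-4-methoxyphenyl][4-(tert-butyldimethylsilyloxy)-3-methoxyphenyl]methyl]-4-oxobutyl acetate | COc1cc(ccc1O[Si](C)(C)C(C)(C)C)[C@H]([C@@H](COC(C)=O)CC=O)c1cc(O[Si](C)(C)C(C)(C)C)c(OC)cc1C(OC)OC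
F7 | step 7 | [(1S,2R)-7-(tert-butyldimethylsilyloxy)-1-[4-(tert-butyldimethylsilyloxy)-3-methoxyphenyl]-3-formyl-6-methoxy-1,2-dihydronaphthalen-2-yl]methyl acetate | COc1cc([C@H]2c3cc(O[Si](C)(C)C(C)(C)C)c(OC)cc3C=C(C=O)[C@@H]2COC(C)=O)ccc1O[Si](C)(C)C(C)(C)C
F8 | step 8 | [(1S,2R)-7-acetoxy-1-(4-acetoxy-3-methoxyphenyl)-3-formyl-6-methoxy-1,2-dihydronaphthalen-2-yl]methyl acetate | COc1cc([C@H]2c3cc(OC(C)=O)c(OC)cc3C=C(C=O)[C@@H]2COC(C)=O)ccc1OC(C)=O
F9 | step 5 | lithium [2-bromo-4-(tert-butyldimethylsilyloxy)-5-methoxyphenyl]{[2-(dimethylamino)ethyl](methyl)amino}methanolate (racemic) | [Li+].[O-]C(N(C)CCN(C)C)c1cc(OC)c(O[Si](C)(C)C(C)(C)C)cc1Br
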